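Whether a reading at 2.0 d is worth waiting for depends on what can still move by then. In the south-west run product reads 36.9 % at 4.00 h and 37.4 % at 30.0 h, with 61.7 % of the starting material still present.

in all of them: partner 0.0144 M; catalyst 3.6 mM
- north-west: starting material 0.016 M; protic impurity 7.2 mM; run made earlier
- south-west: starting material 0.036 M; protic impurity 7.2 mM; run made earlier
- flask: starting material 0.024 M; protic impurity 7.20 mM; time 2.0 d

- north-west (time / h: starting material / %, product / %): 2.50: 48.5, 51.8; 4.00: 39.1, 60.8; 6.00: 33.9, 66.8; 10.0: 29.0, 71.6; 20.0: 25.5, 74.1; 30.0: 25.1, 75.4
- south-west (time / h: starting material / %, product / %): 2.50: 65.1, 34.2; 4.00: 63.1, 36.9; 6.00: 62.4, 36.7; 10.0: 63.3, 36.9; 20.0: 62.7, 37.0; 30.0: 61.7, 37.4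

(scatter of a reading: 0.5 percentage points)



1. starting material present at 2.0 d, in percent of the starting material charged
2. product present at 2.0 d, in percent of the starting material charged

Partner is charged below starting material in each of the three flasks, so it is taken as the limiting reagent and its balance is written, counting one partner per product. The lost share is the fraction of charged partner not found as product at the last reading: 16.2 % in the north-west run and 6.50 % in the south-west run, smaller in the run with more starting material. The loss number is the lost share times the starting material charge over the protic impurity charge. These readings give 0.360 and 0.325, with a mean of 0.343. Both runs held the impurity charge at 7.2 mM, so the proportionality to that charge is an assumption.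

For this flask the loss number gives a lost share of 10.3 %, hence product at 53.8 % of the starting material charged, against 60.0 % with no partner lost. The decision is to charge as listed and keep the reading time.

The forecast gives 46.3 % and 53.7 %, holding that “partner is probably exhausted”; the reckoning above, made by another route, gave 53.8 % for product.

The flask gives 46.3 % and 53.7 %, as forecast. At 2.00 d it holds 0.00151 M of quenched reagent, 10.5 % of the partner charge, with partner at 0 %. That share returns a loss number of 0.350 for this flask.

    starting material + partner + catalyst → catalyst + product (k = 10000 L² mol⁻² h⁻¹)
    partner + protic impurity → quenched reagent (k = 11.0 L mol⁻¹ h⁻¹)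

In the neighbour flask with 0.018 M of protic impurity, the loss number gives a lost share of 25.7 %, so product at 44.6 %. The computed neighbour flask gives 46.8 %.

(Readings and results come from a simulation for an exercise, and the scatter is random.)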